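The route forms the C3–C4 bond of the tetrahydrofuran ring (O1, C2, C3, C4, C5) by a reductive radical cyclisation. The hydroxymethyl carbon C9 hangs on C3, which lies between C2 (bearing the aryl group and O1) and C4 (bearing the benzylic carbon C7′). The C3–C9 unit is therefore carried as an oxirane and C4–C7′ as a styrene-type alkene, linked through the O1–C5 ether. Cp2TiCl turns the oxirane into a C3 radical that closes the ring 5-exo and sets C3 and C4 from C2 in one operation. The precursor is the enantiopure cinnamyl ether of a 1-aryl-2,3-epoxypropan-1-ol. Only its carbinol centre matters, because the oxirane carbon becomes planar in the radical.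

Key step: step 6

Remark: the benzylic carbinol carbon keeps one spatial arrangement throughout; its descriptor reads S in the allylic alcohol, R in the epoxy alcohol and its ether, and S again in the tetrahydrofuran, only because the priority of the neighbouring carbon changes.

Step 1
Reactants: 1 4-(benzyloxy)-3-methoxybenzaldehyde (O-benzylvanillin); 2 vinylmagnesium bromide
Product: 3 rac-1-[4-(benzyloxy)-3-methoxyphenyl]prop-2-en-1-ol
Conditions: THF, −78 → 0 °C; sat. aq NH4Cl
Reagents that add atoms: none
Why: Grignard 1,2-addition of the vinyl nucleophile to the aromatic aldehyde should be clean at low temperature; the new carbinol centre forms as a racemate and is resolved in step 2.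

Step 2
Reactants: 3 rac-1-[4-(benzyloxy)-3-methoxyphenyl]prop-2-en-1-ol
Product: 4 (R)-[4-(benzyloxy)-3-methoxyphenyl][(2S)-oxiran-2-yl]methanol (erythro epoxy alcohol)
Conditions: Ti(OiPr)4 (0.2 equiv), D-(−)-diisopropyl tartrate (0.25 equiv), t-BuOOH (0.45 equiv, anhydrous), 4 Å MS, CH2Cl2, −20 °C; aq tartaric acid work-up
Reagents that add atoms: tert-butyl hydroperoxide, CC(C)(C)OO
Why: Sharpless kinetic resolution by asymmetric epoxidation: with the D-tartrate ligand the (S)-alcohol, whose carbinol carbon has the arrangement of C2 in the target, should be epoxidised far faster than its antipode and on the face that gives the erythro product, while the substoichiometric peroxide stops the reaction before the (R)-alcohol is consumed.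

Step 3
Reactants: 5 (E)-3-(3,4-dimethoxyphenyl)prop-2-enoic acid
Product: 7 (E)-3-(3,4-dimethoxyphenyl)prop-2-en-1-ol, via mixed carbonic anhydride 6 (not isolated)
Conditions: ClCO2Et, Et3N, THF, 0 °C; then NaBH4, THF–H2O, 0 °C → rt
Reagents that add atoms: none
Why: Chemoselective borohydride reduction of a mixed carbonic anhydride: the activated acyl group should be reduced to the primary alcohol faster than hydride adds to the conjugated alkene, so the E double bond is kept.

Step 4
Reactants: 7 (E)-3-(3,4-dimethoxyphenyl)prop-2-en-1-ol
Product: 8 4-[(E)-3-bromoprop-1-enyl]-1,2-dimethoxybenzene (3,4-dimethoxycinnamyl bromide)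
Conditions: PBr3 (0.4 equiv), Et2O, 0 °C; used at once without purification
Reagents that add atoms: phosphorus tribromide, BrP(Br)Br
Why: Conversion of an allylic alcohol into the bromide with PBr3 (substitution through the phosphite ester); direct and allylic displacement both end at the conjugated primary E-bromide, which is labile and is therefore used immediately.

Step 5
Reactants: 4 (R)-[4-(benzyloxy)-3-methoxyphenyl][(2S)-oxiran-2-yl]methanol; 8 3,4-dimethoxycinnamyl bromide
Product: 9 (2S)-2-[(R)-[4-(benzyloxy)-3-methoxyphenyl]{[(E)-3-(3,4-dimethoxyphenyl)prop-2-enyl]oxy}methyl]oxirane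
Conditions: NaH (1.1 equiv) added in portions to 4 + 8 (1.3 equiv), THF–DMF (4:1), 0 °C → rt
Reagents that add atoms: none
Why: Williamson ether synthesis in which the sodium alkoxide is generated in the presence of the very reactive allylic bromide and should be alkylated before Payne-type epoxide migration can occur; no stereocentre is touched.

Step 6
Reactants: 9 (2S)-2-[(R)-[4-(benzyloxy)-3-methoxyphenyl]{[(E)-3-(3,4-dimethoxyphenyl)prop-2-enyl]oxy}methyl]oxirane
Product: 11 [(2S,3R,4R)-2-[4-(benzyloxy)-3-methoxyphenyl]-4-(3,4-dimethoxybenzyl)tetrahydrofuran-3-yl]methanol (O-benzyl ether of the target), via bis(Cp2TiCl) adduct 10 (not isolated)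
Conditions: Cp2TiCl2 (2.5 equiv), Zn dust, THF, rt; the green Cp2TiCl solution added dropwise to 9 in THF, rt; then 1 M aq HCl, 0 °C
Reagents that add atoms: none
Why: Cp2TiCl (trivalent titanium) transfers one electron to the oxirane and breaks its C3–O bond homolytically, giving the secondary β-titanoxy radical at C3; this adds to C4 of the cinnamyl alkene, and the resulting benzylic C7′ radical is reduced by a second Cp2TiCl to the tetravalent-titanium species 10, whose C–Ti and O–Ti bonds are protonated on acidic work-up. The closest known reaction type is the reductive epoxide-opening radical cyclisation of epoxy allyl and cinnamyl ethers mediated by Cp2TiCl, which is established for this substrate class. The tetrahydrofuran ring (O1, C2, C3, C4, C5) closes 5-exo-trig, kinetically preferred over 6-endo and made fast and irreversible by the styrene acceptor. C3 is controlled by the existing C2 centre: in a chair-like transition state the C2 aryl group sits pseudo-equatorial and the CH2O–Ti arm on the radical carbon turns away from it, so C9 should end trans to the aryl group. C4 is set in the same transition state, where the alkene arm is pseudo-equatorial and cis to the substituent on the radical carbon, so the 3,4-dimethoxybenzyl group should end cis to C9 and trans to the aryl group. The step needs ring closure to outrun capture of the C3 radical by a second titanium centre (which would lead to deoxygenation or plain reduction); slow addition of Cp2TiCl and the high rate of radical addition to a styrene should secure this.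

Step 7
Reactants: 11 [(2S,3R,4R)-2-[4-(benzyloxy)-3-methoxyphenyl]-4-(3,4-dimethoxybenzyl)tetrahydrofuran-3-yl]methanol
Product: 12 [(2S,3R,4R)-4-(3,4-dimethoxybenzyl)-2-(4-hydroxy-3-methoxyphenyl)tetrahydrofuran-3-yl]methanol (4′-O-methyllariciresinol)
Conditions: H2 (1 atm), 10% Pd/C, EtOAc, rt
Reagents that add atoms: none
Why: Catalytic hydrogenolysis of an aryl benzyl ether; under neutral conditions at atmospheric pressure and with the reaction stopped at full conversion, the benzylic C2–O1 ring bond, the methyl ethers and the three stereocentres should remain intact.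

Compound list
1 | 4-(benzyloxy)-3-methoxybenzaldehyde (O-benzylvanillin) | COc1cc(C=O)ccc1OCc1ccccc1 | starting material
2 | vinylmagnesium bromide | C=C[Mg]Br | starting material
3 | rac-1-[4-(benzyloxy)-3-methoxyphenyl]prop-2-en-1-ol (racemate) | COc1cc(C(O)C=C)ccc1OCc1ccccc1 | intermediate
4 | (R)-[4-(benzyloxy)-3-methoxyphenyl][(2S)-oxiran-2-yl]methanol (erythro) | COc1cc([C@@H](O)[C@@H]2CO2)ccc1OCc1ccccc1 | intermediate
5 | (E)-3-(3,4-dimethoxyphenyl)prop-2-enoic acid | COc1ccc(/C=C/C(=O)O)cc1OC | starting material
6 | ethoxycarbonyl (E)-3-(3,4-dimethoxyphenyl)prop-2-enoate (mixed carbonic anhydride, not isolated) | COc1ccc(/C=C/C(=O)OC(=O)OCC)cc1OC | intermediate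
7 | (E)-3-(3,4-dimethoxyphenyl)prop-2-en-1-ol | COc1ccc(/C=C/CO)cc1OC | intermediate
8 | 4-[(E)-3-bromoprop-1-enyl]-1,2-dimethoxybenzene | COc1ccc(/C=C/CBr)cc1OC | intermediate
9 | (2S)-2-[(R)-[4-(benzyloxy)-3-methoxyphenyl]{[(E)-3-(3,4-dimethoxyphenyl)prop-2-enyl]oxy}methyl]oxirane | COc1cc([C@@H](OC/C=C/c2ccc(OC)c(OC)c2)[C@@H]2CO2)ccc1OCc1ccccc1 | intermediate
10 | bis(Cp2TiCl) adduct: compound 11 in which the C9 oxygen and C7′ each carry a Cp2TiCl unit (tetravalent titanium, C7′ configuration undefined, cyclopentadienyl rings drawn σ-bonded, not isolated) | COc1cc([C@H]2OC[C@H](C(c3ccc(OC)c(OC)c3)[Ti](Cl)(C4C=CC=C4)C5C=CC=C5)[C@@H]2CO[Ti](Cl)(C6C=CC=C6)C7C=CC=C7)ccc1OCc8ccccc8 | intermediate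
11 | [(2S,3R,4R)-2-[4-(benzyloxy)-3-methoxyphenyl]-4-(3,4-dimethoxybenzyl)tetrahydrofuran-3-yl]methanol | COc1cc([C@H]2OC[C@H](Cc3ccc(OC)c(OC)c3)[C@@H]2CO)ccc1OCc1ccccc1 | intermediate
12 | [(2S,3R,4R)-4-(3,4-dimethoxybenzyl)-2-(4-hydroxy-3-methoxyphenyl)tetrahydrofuran-3-yl]methanol (4′-O-methyllariciresinol) | COc1cc([C@H]2OC[C@H](Cc3ccc(OC)c(OC)c3)[C@@H]2CO)ccc1O | target

Total step count: 7.
Longest linear sequence: 5 steps (steps 1, 2, 5, 6, 7 from compound 1; equally steps 3, 4, 5, 6, 7 from compound 5).

Steps most likely to fail

Step 6. The C3 radical may be intercepted by a second trivalent titanium before it reaches the alkene, so that the oxirane oxygen is lost by β-elimination or the chain is reduced without ring closure; the closure may also proceed with weak facial control. The fallback sets out from 9 and comes back to the route at 12. The oxirane of 9 is opened at its terminal carbon with sodium benzyloxide (BnOH, NaH, DMF, 60 °C) to give (1R,2S)-3-(benzyloxy)-1-[4-(benzyloxy)-3-methoxyphenyl]-1-{[(E)-3-(3,4-dimethoxyphenyl)prop-2-enyl]oxy}propan-2-ol F1. Acylation with phenyl chlorothionoformate (pyridine, DMAP, CH2Cl2) gives the corresponding O-phenyl thionocarbonate F2. Bu3SnH and AIBN in refluxing benzene, with slow addition of the stannane, generate the same C3 radical by C–O homolysis (Barton–McCombie-type radical generation) without any metal that can trap it. It should close 5-exo onto the cinnamyl alkene and take hydrogen from the stannane, giving (2S,3R,4R)-3-(benzyloxymethyl)-2-[4-(benzyloxy)-3-methoxyphenyl]-4-(3,4-dimethoxybenzyl)tetrahydrofuran F3. Hydrogenolysis of both benzyl ethers (H2, Pd/C, EtOAc) then gives 12.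

Step 2. The rate difference between the enantiomers may be too small at the chosen conversion, which erodes the enantiomeric purity of the epoxy alcohol; epoxidation of the monosubstituted alkene may be slow; and the Lewis-acidic titanium alkoxide may open the terminal oxirane or ionise the electron-rich benzylic carbinol. The fallback sets out from 3 and comes back at 4. Lipase-catalysed acylation (immobilised Candida antarctica lipase B, vinyl acetate, toluene, rt), run past half conversion, should acetylate the (R)-alcohol and leave (S)-1-[4-(benzyloxy)-3-methoxyphenyl]prop-2-en-1-ol F4, which is separated from the acetate. Hydroxyl-directed epoxidation of F4 with VO(acac)2 (catalytic) and t-BuOOH in CH2Cl2 at 0 °C is expected to favour the erythro isomer 4. The minor threo epimer, (R)-[4-(benzyloxy)-3-methoxyphenyl][(2R)-oxiran-2-yl]methanol F5, is removed by chromatography.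

Step 5. The electron-rich cinnamyl bromide may ionise and oligomerise faster than it alkylates, and the alkoxide of 4 that is left waiting may undergo epoxide migration (Payne rearrangement). The fallback sets out from 4 and comes back at 9. Alkylation with the stable and reactive allyl bromide (NaH, Bu4NI catalytic, THF, 0 °C) gives (2S)-2-[(R)-(allyloxy)[4-(benzyloxy)-3-methoxyphenyl]methyl]oxirane F6. Cross-metathesis of F6 with purchased 3,4-dimethoxystyrene (C=Cc1ccc(OC)c(OC)c1, excess) using the second-generation Grubbs catalyst in CH2Cl2 at 40 °C should give the E-cinnamyl ether 9. This variant also makes steps 3 and 4 unnecessary.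

Further compounds
F1 | step 6 | (1R,2S)-3-(benzyloxy)-1-[4-(benzyloxy)-3-methoxyphenyl]-1-{[(E)-3-(3,4-dimethoxyphenyl)prop-2-enyl]oxy}propan-2-ol | COc1cc([C@@H](OC/C=C/c2ccc(OC)c(OC)c2)[C@@H](O)COCc2ccccc2)ccc1OCc1ccccc1
F2 | step 6 | O-[(1R,2S)-3-(benzyloxy)-1-[4-(benzyloxy)-3-methoxyphenyl]-1-{[(E)-3-(3,4-dimethoxyphenyl)prop-2-enyl]oxy}propan-2-yl] O-phenyl carbonothioate | COc1cc([C@@H](OC/C=C/c2ccc(OC)c(OC)c2)[C@@H](OC(=S)Oc2ccccc2)COCc2ccccc2)ccc1OCc1ccccc1
F3 | step 6 | (2S,3R,4R)-3-(benzyloxymethyl)-2-[4-(benzyloxy)-3-methoxyphenyl]-4-(3,4-dimethoxybenzyl)tetrahydrofuran | COc1cc([C@H]2OC[C@H](Cc3ccc(OC)c(OC)c3)[C@@H]2COCc4ccccc4)ccc1OCc1ccccc1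
F4 | step 2 | (S)-1-[4-(benzyloxy)-3-methoxyphenyl]prop-2-en-1-ol | COc1cc([C@@H](O)C=C)ccc1OCc1ccccc1
F5 | step 2 | (R)-[4-(benzyloxy)-3-methoxyphenyl][(2R)-oxiran-2-yl]methanol (threo epimer of 4) | COc1cc([C@@H](O)[C@H]2CO2)ccc1OCc1ccccc1
F6 | step 5 | (2S)-2-[(R)-(allyloxy)[4-(benzyloxy)-3-methoxyphenyl]methyl]oxirane | COc1cc([C@@H](OCC=C)[C@@H]2CO2)ccc1OCc1ccccc1
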